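**Plan**

1. Retrosynthesis: the C13–Cl bond and the two acetate C–O bonds are cut first (the one at C8 with inversion), then the lactone bond C12–O6, which leaves a C6,C12-diol. The C6–C7 bond is cut by a retro-[2,3]-Wittig shift to a thirteen-membered ether with oxygen between C6 and C13. That ether is opened at O–C13, C7=C11 is cut by olefination, C9–C10 and C3–C4 by alkenyl-metal/epoxide opening, and C1=C10 by a Wittig reaction.
2. Forward: a linear chain is built from (Z)-3-iodobut-2-en-1-ol. The thirteen-membered ether closes first, contracts to the ten-membered carbocycle in the key step, and the γ-lactone closes last.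
3. Stereochemistry: C2 and C8 come from methyl (S)-glycidate. C8 is carried as 8S, the epimer of the target, because the C6 carbanion is expected to add anti to the allylic C8–O bond; it is inverted when its acetate is put on. C7 follows from C8 and C6 from the C7=C11 geometry in the key step. C11 comes from a Sharpless epoxidation, and both Z olefins from Z-alkenyl iodides.
4. The C12 oxygen is a silyl ether, so that no benzylic C–H competes in the lithiation. Locants C1–C13 are those of the germacrane skeleton; PMB = 4-methoxybenzyl, TBS = tert-butyldimethylsilyl, TIPS = triisopropylsilyl.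

Key step: step 17

Remark: (Z)-3-iodobut-2-en-1-ol, methyl (S)-glycidate, triethyl phosphonoacetate and benzyl chloromethyl ether are taken as purchased.

Step 1
Reactants: 1 triethyl phosphonoacetate; 2 benzyl chloromethyl ether
Product: 3 ethyl 3-(benzyloxy)-2-(diethoxyphosphoryl)propanoate
Conditions: NaH, THF, 0 °C; then 2 (0.9 equiv), 0 °C to rt
Reagents that add atoms: none
Why: C-alkylation of the sodium salt of a doubly stabilized phosphonate carbanion with a reactive α-chloro ether is an ordinary SN2 enolate alkylation, and the slight excess of 1 holds back double alkylation.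

Step 2
Reactants: 3 ethyl 3-(benzyloxy)-2-(diethoxyphosphoryl)propanoate
Product: 4 ethyl 2-(diethoxyphosphoryl)-3-hydroxypropanoate
Conditions: H2 (1 atm), Pd/C, EtOH, rt
Reagents that add atoms: none
Why: Hydrogenolysis of a benzyl ether over palladium on carbon runs under neutral conditions that leave the phosphonate, the ester and the new β-hydroxy group in place.

Step 3
Reactants: 4 ethyl 2-(diethoxyphosphoryl)-3-hydroxypropanoate
Product: 5 ethyl 3-(TBS-oxy)-2-(diethoxyphosphoryl)propanoate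
Conditions: TBSCl, imidazole, CH2Cl2, 0 °C
Reagents that add atoms: tert-butyldimethylsilyl chloride, CC(C)(C)[Si](C)(C)Cl
Why: Silylation of a primary alcohol with a silyl chloride and imidazole is a standard protection and at 0 °C it is faster than base-induced loss of the β-oxygen from the phosphonate.

Step 4
Reactants: 6 (Z)-3-iodobut-2-en-1-ol
Product: 7 (Z)-3-iodobut-2-enyl 4-methoxybenzyl ether
Conditions: NaH, 4-methoxybenzyl chloride, tetrabutylammonium iodide (cat.), THF, 0 °C to rt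
Reagents that add atoms: 4-methoxybenzyl chloride, COc1ccc(CCl)cc1
Why: Williamson etherification of the primary allylic alkoxide puts on a 4-methoxybenzyl group that survives the organometallic steps and later leaves oxidatively beside silyl ethers and an allylic chloride.

Step 5
Reactants: 7 (Z)-3-iodobut-2-enyl 4-methoxybenzyl ether; 8 methyl (S)-glycidate
Product: 11 methyl (2S,4Z)-2-hydroxy-6-(PMB-oxy)-4-methylhex-4-enoate, via alkenyllithium 9 (not isolated), via alkenylmagnesium bromide 10 (not isolated)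
Conditions: t-BuLi (2.1 equiv), Et2O, −78 °C; MgBr2·OEt2, −78 to −40 °C; CuBr·SMe2 (10 mol%), 8, THF, −40 to −20 °C; H2O
Reagents that add atoms: none
Why: Iodine–lithium exchange with retention of the olefin geometry, transmetalation to magnesium and copper-catalysed SN2 opening of the glycidic ester at its CH2 end form C3–C4, so that C2 is taken over unchanged from (S)-glycidate and C4=C5 stays Z.

Step 6
Reactants: 11 methyl (2S,4Z)-2-hydroxy-6-(PMB-oxy)-4-methylhex-4-enoate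
Product: 12 methyl (2S,4Z)-6-(PMB-oxy)-4-methyl-2-(TIPS-oxy)hex-4-enoate
Conditions: TIPSOTf, 2,6-lutidine, CH2Cl2, 0 °C
Reagents that add atoms: triisopropylsilyl trifluoromethanesulfonate, CC(C)[Si](C(C)C)(C(C)C)OS(=O)(=O)C(F)(F)F
Why: Silylation of the secondary alcohol with a silyl triflate and a hindered pyridine base is routine, and the bulky triisopropylsilyl group is chosen because it does not migrate to the neighbouring alkenyllithium carbon in step 9 and outlasts both tert-butyldimethylsilyl ethers at the end.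

Step 7
Reactants: 12 methyl (2S,4Z)-6-(PMB-oxy)-4-methyl-2-(TIPS-oxy)hex-4-enoate
Product: 13 (2S,4Z)-6-(PMB-oxy)-4-methyl-2-(TIPS-oxy)hex-4-enal
Conditions: i-Bu2AlH (1.1 equiv), CH2Cl2, −78 °C; aqueous potassium sodium tartrate
Reagents that add atoms: none
Why: Reduction of an α-silyloxy methyl ester with diisobutylaluminium hydride at −78 °C stops at the aldehyde because the aluminium hemiacetal holds until work-up, and the α-centre is not epimerised.

Step 8
Reactants: 13 (2S,4Z)-6-(PMB-oxy)-4-methyl-2-(TIPS-oxy)hex-4-enal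
Product: 14 (2Z,4S,6Z)-2-iodo-8-(PMB-oxy)-6-methyl-4-(TIPS-oxy)octa-2,6-diene
Conditions: ethyltriphenylphosphonium iodide, n-BuLi, THF, rt; I2, −78 °C; NaN(SiMe3)2, −20 °C; then 13, −78 to −20 °C
Reagents that add atoms: ethyltriphenylphosphonium iodide, CC[P+](c1ccccc1)(c1ccccc1)c1ccccc1.[I-]; iodine, [I][I]
Why: The Stork–Zhao variant of the Wittig reaction with the α-iodoethylidene ylide gives the trisubstituted alkenyl iodide with iodine cis to the C2 chain, which fixes the Z geometry of the later C1=C10 olefin.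

Step 9
Reactants: 14 (2Z,4S,6Z)-2-iodo-8-(PMB-oxy)-6-methyl-4-(TIPS-oxy)octa-2,6-diene; 8 methyl (S)-glycidate
Product: 17 methyl (2S,4Z,6S,8Z)-2-hydroxy-10-(PMB-oxy)-4,8-dimethyl-6-(TIPS-oxy)deca-4,8-dienoate, via alkenyllithium 15 (not isolated), via alkenylmagnesium bromide 16 (not isolated)
Conditions: t-BuLi (2.1 equiv), Et2O, −78 °C; MgBr2·OEt2, −78 to −40 °C; CuBr·SMe2 (10 mol%), 8, THF, −40 to −20 °C; H2O
Reagents that add atoms: none
Why: The same exchange, transmetalation and copper-catalysed glycidate opening form C9–C10 with retention of the Z geometry, and C8 is taken over from (S)-glycidate as the 8S centre, on purpose the epimer of the target, because this configuration steers the carbanion in step 17.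

Step 10
Reactants: 17 methyl (2S,4Z,6S,8Z)-2-hydroxy-10-(PMB-oxy)-4,8-dimethyl-6-(TIPS-oxy)deca-4,8-dienoate
Product: 18 methyl (2S,4Z,6S,8Z)-2-(TBS-oxy)-10-(PMB-oxy)-4,8-dimethyl-6-(TIPS-oxy)deca-4,8-dienoate
Conditions: TBSOTf, 2,6-lutidine, CH2Cl2, 0 °C
Reagents that add atoms: tert-butyldimethylsilyl trifluoromethanesulfonate, CC(C)(C)[Si](C)(C)OS(=O)(=O)C(F)(F)F
Why: Silylation of the hindered α-hydroxy ester with a silyl triflate is routine, and a tert-butyldimethylsilyl ether is chosen for C8 because it can later be cleaved while the C2 triisopropylsilyl ether stays.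

Step 11
Reactants: 18 methyl (2S,4Z,6S,8Z)-2-(TBS-oxy)-10-(PMB-oxy)-4,8-dimethyl-6-(TIPS-oxy)deca-4,8-dienoate
Product: 19 (2S,4Z,6S,8Z)-2-(TBS-oxy)-10-(PMB-oxy)-4,8-dimethyl-6-(TIPS-oxy)deca-4,8-dienal
Conditions: i-Bu2AlH (1.1 equiv), CH2Cl2, −78 °C; aqueous potassium sodium tartrate
Reagents that add atoms: none
Why: Partial reduction of the α-silyloxy methyl ester with diisobutylaluminium hydride at −78 °C again stops at the aldehyde without epimerising C8.

Step 12
Reactants: 19 (2S,4Z,6S,8Z)-2-(TBS-oxy)-10-(PMB-oxy)-4,8-dimethyl-6-(TIPS-oxy)deca-4,8-dienal; 5 ethyl 3-(TBS-oxy)-2-(diethoxyphosphoryl)propanoate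
Product: 20 ethyl (2E,4S,6Z,8S,10Z)-4-(TBS-oxy)-2-[(TBS-oxy)methyl]-12-(PMB-oxy)-6,10-dimethyl-8-(TIPS-oxy)dodeca-2,6,10-trienoate
Conditions: 5 (1.3 equiv), LiCl, DBU, MeCN, 0 °C to rt
Reagents that add atoms: none
Why: Horner–Wadsworth–Emmons olefination with an α-substituted phosphonoacetate under mild LiCl and amine conditions gives the E enoate, which places the ester carbon C13 trans and the silyloxymethyl carbon C12 cis to C8 without epimerising the α-silyloxy aldehyde.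

Step 13
Reactants: 20 ethyl (2E,4S,6Z,8S,10Z)-4-(TBS-oxy)-2-[(TBS-oxy)methyl]-12-(PMB-oxy)-6,10-dimethyl-8-(TIPS-oxy)dodeca-2,6,10-trienoate
Product: 21 (2Z,4S,6Z,8S,10Z)-4-(TBS-oxy)-2-[(TBS-oxy)methyl]-12-(PMB-oxy)-6,10-dimethyl-8-(TIPS-oxy)dodeca-2,6,10-trien-1-ol
Conditions: i-Bu2AlH (2.5 equiv), CH2Cl2, −78 °C; aqueous potassium sodium tartrate
Reagents that add atoms: none
Why: Diisobutylaluminium hydride reduces the conjugated ester by 1,2-addition to the primary allylic alcohol and leaves the olefin geometries and all ethers untouched.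

Step 14
Reactants: 21 (2Z,4S,6Z,8S,10Z)-4-(TBS-oxy)-2-[(TBS-oxy)methyl]-12-(PMB-oxy)-6,10-dimethyl-8-(TIPS-oxy)dodeca-2,6,10-trien-1-ol
Product: 23 (2E,4S,6Z,8S,10Z)-1-chloro-4-(TBS-oxy)-2-[(TBS-oxy)methyl]-12-(PMB-oxy)-6,10-dimethyl-8-(TIPS-oxy)dodeca-2,6,10-triene, via C13 mesylate 22 (not isolated)
Conditions: MsCl, 2,4,6-collidine, LiCl, DMF, 0 °C
Reagents that add atoms: lithium chloride, [Li+].[Cl-]
Why: Mesylation in the presence of chloride converts the primary allylic alcohol through mesylate 22 into the allylic chloride by direct SN2 displacement, without allylic transposition and without loss of the silyl or 4-methoxybenzyl ethers.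

Step 15
Reactants: 23 (2E,4S,6Z,8S,10Z)-1-chloro-4-(TBS-oxy)-2-[(TBS-oxy)methyl]-12-(PMB-oxy)-6,10-dimethyl-8-(TIPS-oxy)dodeca-2,6,10-triene
Product: 24 (2Z,5S,6Z,9S,10E)-12-chloro-9-(TBS-oxy)-11-[(TBS-oxy)methyl]-3,7-dimethyl-5-(TIPS-oxy)dodeca-2,6,10-trien-1-ol
Conditions: DDQ, CH2Cl2/pH 7 buffer, 0 °C
Reagents that add atoms: none
Why: Oxidative cleavage of the 4-methoxybenzyl ether with DDQ in buffered wet dichloromethane frees the C6 alcohol and tolerates the allylic chloride, the silyl ethers and the trisubstituted olefins.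

Step 16
Reactants: 24 (2Z,5S,6Z,9S,10E)-12-chloro-9-(TBS-oxy)-11-[(TBS-oxy)methyl]-3,7-dimethyl-5-(TIPS-oxy)dodeca-2,6,10-trien-1-ol
Product: 25 (3Z,5S,7Z,9S,11Z)-5-(TBS-oxy)-3-[(TBS-oxy)methyl]-7,11-dimethyl-9-(TIPS-oxy)-1-oxacyclotrideca-3,7,11-triene (ring bonds at C7=C11 trans)
Conditions: NaH, tetrabutylammonium iodide (cat.), THF (0.003 M, slow addition), 50 °C
Reagents that add atoms: none
Why: Intramolecular Williamson etherification of the C6 alkoxide with the primary allylic chloride at C13 under high dilution closes the thirteen-membered ether, a large-ring closure of the kind used to make macrocyclic diallylic ethers.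

Step 17
Reactants: 25 (3Z,5S,7Z,9S,11Z)-5-(TBS-oxy)-3-[(TBS-oxy)methyl]-7,11-dimethyl-9-(TIPS-oxy)-1-oxacyclotrideca-3,7,11-triene
Product: 27 (1R,2Z,5S,6Z,9S,10S)-9-(TBS-oxy)-10-[3-(TBS-oxy)prop-1-en-2-yl]-3,7-dimethyl-5-(TIPS-oxy)cyclodeca-2,6-dien-1-ol, via C6-lithio ether 26 (not isolated)
Conditions: n-BuLi (2 equiv), THF, −78 to −25 °C; H2O
Reagents that add atoms: none
Why: n-BuLi removes a C6 proton, allylic and α to the ring oxygen, and the α-alkoxy organolithium 26 bonds through C6 to C7 in a five-membered envelope transition state while O–C13 breaks and C11=C13 forms, which is the [2,3]-Wittig rearrangement in its known transannular, ring-contracting form for thirteen-membered diallylic ethers. The ten-membered carbocycle closes by this suprafacial transannular C6–C7 bond formation inside the thirteen-membered ring, so that the ether ring contracts and no open chain has to be cyclized. C7 is set by the C8 silyloxy centre: allylic 1,3-strain against the cis CH2OTBS group holds H8 in the olefin plane and the carbanion adds anti to the C8–O bond, which from the 8S ether gives the C7 configuration of the target. C6 is set relative to C7 by the olefin geometry, because with C8 trans to C13 and the C5 vinyl group exo on the envelope the anti, 6,7-trans arrangement results. The step needs lithiation at C6 and not at C13 or C12, which is expected because both of these flank the fully substituted C11 under the bulky silyl ether, no benzylic ether is present, and a C13 anion could rearrange only by attacking the fully substituted C4; the two Z ring olefins and the silyl ethers are not touched below −25 °C.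

Step 18
Reactants: 27 (1R,2Z,5S,6Z,9S,10S)-9-(TBS-oxy)-10-[3-(TBS-oxy)prop-1-en-2-yl]-3,7-dimethyl-5-(TIPS-oxy)cyclodeca-2,6-dien-1-ol
Product: 28 (1R,2Z,5S,6Z,9S,10S)-9-(TBS-oxy)-10-(3-hydroxyprop-1-en-2-yl)-3,7-dimethyl-5-(TIPS-oxy)cyclodeca-2,6-dien-1-ol
Conditions: HF·pyridine, pyridine, THF, 0 °C
Reagents that add atoms: none
Why: Buffered HF·pyridine at 0 °C cleaves the unhindered primary allylic tert-butyldimethylsilyl ether much faster than the secondary one at C8 or the triisopropylsilyl ether at C2, which is a well-used selective desilylation.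

Step 19
Reactants: 28 (1R,2Z,5S,6Z,9S,10S)-9-(TBS-oxy)-10-(3-hydroxyprop-1-en-2-yl)-3,7-dimethyl-5-(TIPS-oxy)cyclodeca-2,6-dien-1-ol
Product: 29 (1R,2Z,5S,6Z,9S,10S)-9-(TBS-oxy)-10-[(2S)-2-(hydroxymethyl)oxiran-2-yl]-3,7-dimethyl-5-(TIPS-oxy)cyclodeca-2,6-dien-1-ol
Conditions: Ti(OiPr)4 (10 mol%), L-(+)-diethyl tartrate (12 mol%), t-BuOOH, 4 Å molecular sieves, CH2Cl2, −20 °C
Reagents that add atoms: tert-butyl hydroperoxide, CC(C)(C)OO
Why: Sharpless asymmetric epoxidation acts only on the primary 2-substituted allylic alcohol, since the C6 alcohol is secondary and its olefin carries a cis substituent, and L-(+)-diethyl tartrate delivers oxygen to the face of C11=C13 that gives the 11S epoxide, so that C11 is set by the reagent.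

Step 20
Reactants: 29 (1R,2Z,5S,6Z,9S,10S)-9-(TBS-oxy)-10-[(2S)-2-(hydroxymethyl)oxiran-2-yl]-3,7-dimethyl-5-(TIPS-oxy)cyclodeca-2,6-dien-1-ol
Product: 32 (2S,6R,7S,8S,11R)-8-(TBS-oxy)-11,13-epoxy-2-(TIPS-oxy)germacra-1(10)Z,4Z-dien-12,6-olide, via epoxy aldehyde 30 (not isolated), via lactol 31 (not isolated)
Conditions: TEMPO (cat.), PhI(OAc)2 (2.5 equiv), CH2Cl2, rt
Reagents that add atoms: none
Why: TEMPO with PhI(OAc)2 oxidises the primary epoxy alcohol to aldehyde 30, which closes with the C6 hydroxyl to lactol 31 and is oxidised on to the γ-lactone, a standard oxidative lactonization of a 1,4-diol that leaves the epoxide, the silyl ethers and the ring olefins alone.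

Step 21
Reactants: 32 (2S,6R,7S,8S,11R)-8-(TBS-oxy)-11,13-epoxy-2-(TIPS-oxy)germacra-1(10)Z,4Z-dien-12,6-olide
Product: 33 (2S,6R,7S,8S,11S)-8-(TBS-oxy)-13-chloro-11-hydroxy-2-(TIPS-oxy)germacra-1(10)Z,4Z-dien-12,6-olide
Conditions: LiCl, AcOH, THF, rt
Reagents that add atoms: lithium chloride, [Li+].[Cl-]
Why: Chloride opens the spiro epoxide of the glycidic lactone by SN2 attack at the primary carbon C13, the only accessible site since C11 is fully substituted and next to the carbonyl, so that the C11–O bond and its configuration are kept.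

Step 22
Reactants: 33 (2S,6R,7S,8S,11S)-8-(TBS-oxy)-13-chloro-11-hydroxy-2-(TIPS-oxy)germacra-1(10)Z,4Z-dien-12,6-olide
Product: 34 (2S,6R,7R,8S,11S)-13-chloro-8,11-dihydroxy-2-(TIPS-oxy)germacra-1(10)Z,4Z-dien-12,6-olide
Conditions: HF·pyridine, THF, 0 °C to rt
Reagents that add atoms: none
Why: HF·pyridine at room temperature removes the secondary tert-butyldimethylsilyl ether at C8 while the bulkier triisopropylsilyl ether at C2 stays, a standard differentiation of these two silyl groups.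

Step 23
Reactants: 34 (2S,6R,7R,8S,11S)-13-chloro-8,11-dihydroxy-2-(TIPS-oxy)germacra-1(10)Z,4Z-dien-12,6-olide
Product: 35 (2S,6R,7R,8R,11S)-8-acetoxy-13-chloro-11-hydroxy-2-(TIPS-oxy)germacra-1(10)Z,4Z-dien-12,6-olide
Conditions: PPh3, DIAD, AcOH, toluene, 0 °C to rt
Reagents that add atoms: acetic acid, CC(=O)O
Why: Mitsunobu esterification with acetic acid activates the C8 alcohol as its oxyphosphonium salt and acetate displaces it with inversion, which turns the 8S carbinol that guided the ring contraction into the 8R acetate of the target, while the tertiary C11 alcohol cannot be activated.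

Step 24
Reactants: 35 (2S,6R,7R,8R,11S)-8-acetoxy-13-chloro-11-hydroxy-2-(TIPS-oxy)germacra-1(10)Z,4Z-dien-12,6-olide
Product: 36 (2S,6R,7R,8R,11S)-8-acetoxy-13-chloro-2,11-dihydroxygermacra-1(10)Z,4Z-dien-12,6-olide
Conditions: aqueous HF (48%), MeCN, rt
Reagents that add atoms: none
Why: Aqueous HF in acetonitrile cleaves the secondary triisopropylsilyl ether under acidic conditions that leave the acetate, the lactone and the chlorohydrin unchanged.

Step 25
Reactants: 36 (2S,6R,7R,8R,11S)-8-acetoxy-13-chloro-2,11-dihydroxygermacra-1(10)Z,4Z-dien-12,6-olide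
Product: 37 (2S,6R,7R,8R,11S)-2,8-diacetoxy-13-chloro-11-hydroxygermacra-1(10)Z,4Z-dien-12,6-olide (CNP0182971.4)
Conditions: Ac2O, pyridine, CH2Cl2, 0 °C to rt
Reagents that add atoms: acetic anhydride, CC(=O)OC(C)=O
Why: Acetylation with acetic anhydride and pyridine esterifies the secondary allylic C2 alcohol with retention, while the hindered tertiary C11 alcohol stays free without a nucleophilic catalyst.

**Compound list**

1 | triethyl phosphonoacetate | CCOC(=O)CP(=O)(OCC)OCC | starting material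
2 | benzyl chloromethyl ether | ClCOCc1ccccc1 | starting material
3 | ethyl 3-(benzyloxy)-2-(diethoxyphosphoryl)propanoate (racemic) | CCOC(=O)C(COCc1ccccc1)P(=O)(OCC)OCC | intermediate
4 | ethyl 2-(diethoxyphosphoryl)-3-hydroxypropanoate (racemic) | CCOC(=O)C(CO)P(=O)(OCC)OCC | intermediate
5 | ethyl 3-(TBS-oxy)-2-(diethoxyphosphoryl)propanoate (racemic) | CCOC(=O)C(CO[Si](C)(C)C(C)(C)C)P(=O)(OCC)OCC | intermediate
6 | (Z)-3-iodobut-2-en-1-ol | OC/C=C(/C)I | starting material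
7 | (Z)-3-iodobut-2-enyl 4-methoxybenzyl ether | COc1ccc(COC/C=C(/C)I)cc1 | intermediate
8 | methyl (2S)-oxirane-2-carboxylate (methyl (S)-glycidate) | COC(=O)[C@@H]1CO1 | starting material
9 | alkenyllithium from 7 (Li in place of I; geometry retained) | COc1ccc(COC/C=C(/C)[Li])cc1 | intermediate
10 | alkenylmagnesium bromide from 7 (MgBr in place of I; geometry retained) | COc1ccc(COC/C=C(/C)[Mg]Br)cc1 | intermediate
11 | methyl (2S,4Z)-2-hydroxy-6-(PMB-oxy)-4-methylhex-4-enoate | COc1ccc(COC/C=C(/C)C[C@H](O)C(=O)OC)cc1 | intermediate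
12 | methyl (2S,4Z)-6-(PMB-oxy)-4-methyl-2-(TIPS-oxy)hex-4-enoate | COc1ccc(COC/C=C(/C)C[C@H](O[Si](C(C)C)(C(C)C)C(C)C)C(=O)OC)cc1 | intermediate
13 | (2S,4Z)-6-(PMB-oxy)-4-methyl-2-(TIPS-oxy)hex-4-enal | COc1ccc(COC/C=C(/C)C[C@H](O[Si](C(C)C)(C(C)C)C(C)C)C=O)cc1 | intermediate
14 | (2Z,4S,6Z)-2-iodo-8-(PMB-oxy)-6-methyl-4-(TIPS-oxy)octa-2,6-diene | COc1ccc(COC/C=C(/C)C[C@H](O[Si](C(C)C)(C(C)C)C(C)C)/C=C(/C)I)cc1 | intermediate
15 | alkenyllithium from 14 (Li in place of I; geometry retained) | COc1ccc(COC/C=C(/C)C[C@H](O[Si](C(C)C)(C(C)C)C(C)C)/C=C(/C)[Li])cc1 | intermediate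
16 | alkenylmagnesium bromide from 14 (MgBr in place of I; geometry retained) | COc1ccc(COC/C=C(/C)C[C@H](O[Si](C(C)C)(C(C)C)C(C)C)/C=C(/C)[Mg]Br)cc1 | intermediate
17 | methyl (2S,4Z,6S,8Z)-2-hydroxy-10-(PMB-oxy)-4,8-dimethyl-6-(TIPS-oxy)deca-4,8-dienoate | COc1ccc(COC/C=C(/C)C[C@H](O[Si](C(C)C)(C(C)C)C(C)C)/C=C(/C)C[C@H](O)C(=O)OC)cc1 | intermediate
18 | methyl (2S,4Z,6S,8Z)-2-(TBS-oxy)-10-(PMB-oxy)-4,8-dimethyl-6-(TIPS-oxy)deca-4,8-dienoate | COc1ccc(COC/C=C(/C)C[C@H](O[Si](C(C)C)(C(C)C)C(C)C)/C=C(/C)C[C@H](O[Si](C)(C)C(C)(C)C)C(=O)OC)cc1 | intermediate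
19 | (2S,4Z,6S,8Z)-2-(TBS-oxy)-10-(PMB-oxy)-4,8-dimethyl-6-(TIPS-oxy)deca-4,8-dienal | COc1ccc(COC/C=C(/C)C[C@H](O[Si](C(C)C)(C(C)C)C(C)C)/C=C(/C)C[C@H](O[Si](C)(C)C(C)(C)C)C=O)cc1 | intermediate
20 | ethyl (2E,4S,6Z,8S,10Z)-4-(TBS-oxy)-2-[(TBS-oxy)methyl]-12-(PMB-oxy)-6,10-dimethyl-8-(TIPS-oxy)dodeca-2,6,10-trienoate | COc1ccc(COC/C=C(/C)C[C@H](O[Si](C(C)C)(C(C)C)C(C)C)/C=C(/C)C[C@H](O[Si](C)(C)C(C)(C)C)/C=C(/C(=O)OCC)CO[Si](C)(C)C(C)(C)C)cc1 | intermediate
21 | (2Z,4S,6Z,8S,10Z)-4-(TBS-oxy)-2-[(TBS-oxy)methyl]-12-(PMB-oxy)-6,10-dimethyl-8-(TIPS-oxy)dodeca-2,6,10-trien-1-ol | COc1ccc(COC/C=C(/C)C[C@H](O[Si](C(C)C)(C(C)C)C(C)C)/C=C(/C)C[C@H](O[Si](C)(C)C(C)(C)C)/C=C(/CO)CO[Si](C)(C)C(C)(C)C)cc1 | intermediate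
22 | methanesulfonate of 21 (C13 mesylate) | COc1ccc(COC/C=C(/C)C[C@H](O[Si](C(C)C)(C(C)C)C(C)C)/C=C(/C)C[C@H](O[Si](C)(C)C(C)(C)C)/C=C(/COS(C)(=O)=O)CO[Si](C)(C)C(C)(C)C)cc1 | intermediate
23 | (2E,4S,6Z,8S,10Z)-1-chloro-4-(TBS-oxy)-2-[(TBS-oxy)methyl]-12-(PMB-oxy)-6,10-dimethyl-8-(TIPS-oxy)dodeca-2,6,10-triene | COc1ccc(COC/C=C(/C)C[C@H](O[Si](C(C)C)(C(C)C)C(C)C)/C=C(/C)C[C@H](O[Si](C)(C)C(C)(C)C)/C=C(/CCl)CO[Si](C)(C)C(C)(C)C)cc1 | intermediate
24 | (2Z,5S,6Z,9S,10E)-12-chloro-9-(TBS-oxy)-11-[(TBS-oxy)methyl]-3,7-dimethyl-5-(TIPS-oxy)dodeca-2,6,10-trien-1-ol | OC/C=C(/C)C[C@H](O[Si](C(C)C)(C(C)C)C(C)C)/C=C(/C)C[C@H](O[Si](C)(C)C(C)(C)C)/C=C(/CCl)CO[Si](C)(C)C(C)(C)C | intermediate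
25 | (3Z,5S,7Z,9S,11Z)-5-(TBS-oxy)-3-[(TBS-oxy)methyl]-7,11-dimethyl-9-(TIPS-oxy)-1-oxacyclotrideca-3,7,11-triene; germacrane locants: O between C6 and C13, 2S, 8S, ring bonds at C7=C11 trans | CC(C)[Si](C(C)C)(C(C)C)O[C@@H]1/C=C(/C)C[C@H](O[Si](C)(C)C(C)(C)C)/C=C(\CO[Si](C)(C)C(C)(C)C)COC/C=C(/C)C1 | intermediate
26 | C6-lithio derivative of 25 (lithium on the ether carbon next to C5) | CC(C)[Si](C(C)C)(C(C)C)O[C@@H]1/C=C(/C)C[C@H](O[Si](C)(C)C(C)(C)C)/C=C(\CO[Si](C)(C)C(C)(C)C)COC([Li])/C=C(/C)C1 | intermediate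
27 | (1R,2Z,5S,6Z,9S,10S)-9-(TBS-oxy)-10-[3-(TBS-oxy)prop-1-en-2-yl]-3,7-dimethyl-5-(TIPS-oxy)cyclodeca-2,6-dien-1-ol; germacrane locants 2S,6R,7S,8S | CC(C)[Si](C(C)C)(C(C)C)O[C@@H]1/C=C(/C)C[C@H](O[Si](C)(C)C(C)(C)C)[C@@H](C(=C)CO[Si](C)(C)C(C)(C)C)[C@@H](/C=C(/C)C1)O | intermediate
28 | (1R,2Z,5S,6Z,9S,10S)-9-(TBS-oxy)-10-(3-hydroxyprop-1-en-2-yl)-3,7-dimethyl-5-(TIPS-oxy)cyclodeca-2,6-dien-1-ol | CC(C)[Si](C(C)C)(C(C)C)O[C@@H]1/C=C(/C)C[C@H](O[Si](C)(C)C(C)(C)C)[C@@H](C(=C)CO)[C@@H](/C=C(/C)C1)O | intermediate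
29 | (1R,2Z,5S,6Z,9S,10S)-9-(TBS-oxy)-10-[(2S)-2-(hydroxymethyl)oxiran-2-yl]-3,7-dimethyl-5-(TIPS-oxy)cyclodeca-2,6-dien-1-ol | CC(C)[Si](C(C)C)(C(C)C)O[C@@H]1/C=C(/C)C[C@H](O[Si](C)(C)C(C)(C)C)[C@@H]([C@]2(CO)CO2)[C@@H](/C=C(/C)C1)O | intermediate
30 | (2R)-oxirane-2-carbaldehyde from 29 (C12 aldehyde; C6 hydroxyl free) | CC(C)[Si](C(C)C)(C(C)C)O[C@@H]1/C=C(/C)C[C@H](O[Si](C)(C)C(C)(C)C)[C@@H]([C@]2(C=O)CO2)[C@@H](/C=C(/C)C1)O | intermediate
31 | C12 lactol of 30 (O6 bonded to C12; lactol carbon unassigned) | CC(C)[Si](C(C)C)(C(C)C)O[C@@H]1/C=C(/C)C[C@H](O[Si](C)(C)C(C)(C)C)[C@@H]2[C@@H](/C=C(/C)C1)OC(O)[C@]23CO3 | intermediate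
32 | (2S,6R,7S,8S,11R)-8-(TBS-oxy)-11,13-epoxy-2-(TIPS-oxy)germacra-1(10)Z,4Z-dien-12,6-olide | CC(C)[Si](C(C)C)(C(C)C)O[C@@H]1/C=C(/C)C[C@H](O[Si](C)(C)C(C)(C)C)[C@@H]2[C@@H](/C=C(/C)C1)OC(=O)[C@]23CO3 | intermediate
33 | (2S,6R,7S,8S,11S)-8-(TBS-oxy)-13-chloro-11-hydroxy-2-(TIPS-oxy)germacra-1(10)Z,4Z-dien-12,6-olide | CC(C)[Si](C(C)C)(C(C)C)O[C@@H]1/C=C(/C)C[C@H](O[Si](C)(C)C(C)(C)C)[C@@H]2[C@@H](/C=C(/C)C1)OC(=O)[C@]2(O)CCl | intermediate
34 | (2S,6R,7R,8S,11S)-13-chloro-8,11-dihydroxy-2-(TIPS-oxy)germacra-1(10)Z,4Z-dien-12,6-olide | CC(C)[Si](C(C)C)(C(C)C)O[C@@H]1/C=C(/C)C[C@H](O)[C@@H]2[C@@H](/C=C(/C)C1)OC(=O)[C@]2(O)CCl | intermediate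
35 | (2S,6R,7R,8R,11S)-8-acetoxy-13-chloro-11-hydroxy-2-(TIPS-oxy)germacra-1(10)Z,4Z-dien-12,6-olide | CC(C)[Si](C(C)C)(C(C)C)O[C@@H]1/C=C(/C)C[C@@H](OC(C)=O)[C@@H]2[C@@H](/C=C(/C)C1)OC(=O)[C@]2(O)CCl | intermediate
36 | (2S,6R,7R,8R,11S)-8-acetoxy-13-chloro-2,11-dihydroxygermacra-1(10)Z,4Z-dien-12,6-olide | O[C@@H]1/C=C(/C)C[C@@H](OC(C)=O)[C@@H]2[C@@H](/C=C(/C)C1)OC(=O)[C@]2(O)CCl | intermediate
37 | (2S,6R,7R,8R,11S)-2,8-diacetoxy-13-chloro-11-hydroxygermacra-1(10)Z,4Z-dien-12,6-olide (CNP0182971.4) | CC(=O)O[C@@H]1/C=C(/C)C[C@@H](OC(C)=O)[C@@H]2[C@@H](/C=C(/C)C1)OC(=O)[C@]2(O)CCl | target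

**Step count and risks**

Total steps: 25 (steps 1–3 make the phosphonate 5; steps 4–25 are the main line).
Longest linear sequence: 22 steps (steps 4–25, from (Z)-3-iodobut-2-en-1-ol).

Steps most likely to fail:

Step 17 (ring contraction). What may go wrong is lithiation at C13 instead of C6, followed by loss of the C8 silyloxide or a shift onto C4; addition to the other face of C7=C11; or a competing [1,2]-shift. Fallback: the route leaves from chloro alcohol 24. Oxidation of its C6 allylic alcohol with MnO2 in CH2Cl2 gives the (Z)-enal chloride F1. F1 is added slowly to CrCl2 in THF at high dilution, so that the allylchromium species formed at C13 adds through C7 to the C6 aldehyde (intramolecular Nozaki–Hiyama allylation). This forms the same C6–C7 bond with the C11=C13 methylene and the anti C6/C7 relation through a chair transition state, needs neither the ether nor a strong base, and comes back to the route at 27.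

Step 23 (inversion at C8). What may go wrong is elimination toward C8=C9, participation of the lactone carbonyl at the activated C8, or no displacement at this hindered secondary centre. Fallback: starting from 34, Dess–Martin periodinane oxidises the C8 carbinol to the 8-ketone F2. NaBH4 with CeCl3·7H2O in MeOH at −78 °C (Luche reduction) should deliver hydride to the face away from the C11 branch on C7 and give the 8R alcohol F3. Acetylation of F3 with Ac2O and pyridine returns to 35.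

Step 12 (olefination). What may go wrong is loss of the β-silyloxy group from the phosphonate anion before it meets the aldehyde, or erosion of the E selectivity. Fallback: starting from aldehyde 19, Knoevenagel condensation with diethyl malonate (TiCl4, pyridine, THF, 0 °C) gives the alkylidene malonate F4. i-Bu2AlH reduces both esters to the 2-alkylidene-1,3-diol F5. One equivalent of MsCl with collidine and LiCl converts the less hindered hydroxymethyl group, trans to C8, into the chloro alcohol F6. TBSCl with imidazole then returns to 23.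

Further compounds
F1 | step 17 | (2Z,5S,6Z,9S,10E)-12-chloro-9-(TBS-oxy)-11-[(TBS-oxy)methyl]-3,7-dimethyl-5-(TIPS-oxy)dodeca-2,6,10-trienal | O=C/C=C(/C)C[C@H](O[Si](C(C)C)(C(C)C)C(C)C)/C=C(/C)C[C@H](O[Si](C)(C)C(C)(C)C)/C=C(/CCl)CO[Si](C)(C)C(C)(C)C
F2 | step 23 | (2S,6R,7R,11S)-13-chloro-11-hydroxy-8-oxo-2-(TIPS-oxy)germacra-1(10)Z,4Z-dien-12,6-olide | CC(C)[Si](C(C)C)(C(C)C)O[C@@H]1/C=C(/C)CC(=O)[C@@H]2[C@@H](/C=C(/C)C1)OC(=O)[C@]2(O)CCl
F3 | step 23 | (2S,6R,7R,8R,11S)-13-chloro-8,11-dihydroxy-2-(TIPS-oxy)germacra-1(10)Z,4Z-dien-12,6-olide | CC(C)[Si](C(C)C)(C(C)C)O[C@@H]1/C=C(/C)C[C@@H](O)[C@@H]2[C@@H](/C=C(/C)C1)OC(=O)[C@]2(O)CCl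
F4 | step 12 | diethyl 2-[(2S,4Z,6S,8Z)-2-(TBS-oxy)-10-(PMB-oxy)-4,8-dimethyl-6-(TIPS-oxy)deca-4,8-dien-1-ylidene]propanedioate | COc1ccc(COC/C=C(/C)C[C@H](O[Si](C(C)C)(C(C)C)C(C)C)/C=C(/C)C[C@H](O[Si](C)(C)C(C)(C)C)C=C(C(=O)OCC)C(=O)OCC)cc1
F5 | step 12 | 2-[(2S,4Z,6S,8Z)-2-(TBS-oxy)-10-(PMB-oxy)-4,8-dimethyl-6-(TIPS-oxy)deca-4,8-dien-1-ylidene]propane-1,3-diol | COc1ccc(COC/C=C(/C)C[C@H](O[Si](C(C)C)(C(C)C)C(C)C)/C=C(/C)C[C@H](O[Si](C)(C)C(C)(C)C)C=C(CO)CO)cc1
F6 | step 12 | (2E,4S,6Z,8S,10Z)-4-(TBS-oxy)-2-(chloromethyl)-12-(PMB-oxy)-6,10-dimethyl-8-(TIPS-oxy)dodeca-2,6,10-trien-1-ol | COc1ccc(COC/C=C(/C)C[C@H](O[Si](C(C)C)(C(C)C)C(C)C)/C=C(/C)C[C@H](O[Si](C)(C)C(C)(C)C)/C=C(/CCl)CO)cc1
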